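**Retrosynthetic overview**
- The tertiary allylic hydroperoxide and the (5E)-alkene are made together in the last step by a singlet-oxygen ene reaction on a 6,7-prenyl-type alkene.
- That alkene comes from cross-metathesis of a terminal homoallylic alcohol with 2-methyl-2-butene.
- Key disconnection C4–C5: asymmetric allylboration joins the coumarin-bearing (E)-enal with an allyl fragment and sets the only stereocentre (4R).
- The enal comes from Mitsunobu O-alkylation of 4-hydroxy-5-methylcoumarin with (E)-4-hydroxy-2-methylbut-2-enal (Wittig from glycolaldehyde).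
- Rings: the benzene ring is bought; the pyranone ring is the only ring formed and is formed first (Claisen condensation/lactonisation of an o-hydroxyacetophenone with diethyl carbonate).

Assumption: 2'-hydroxy-6'-methylacetophenone and the salt-free pentane solution of ˡIpc2B(allyl) are taken as catalogue items; side-chain atoms are numbered C1 (OCH2) to C8.

**Step 1**
Reactants: 1 2'-hydroxy-6'-methylacetophenone
Product: 3 4-hydroxy-5-methyl-2H-chromen-2-one, via β-keto ester 2 (not isolated)
Conditions: NaH (3.5 equiv), (EtO)2CO (excess), toluene, 110 °C; then aq. HCl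
Reagents that add atoms: diethyl carbonate, CCOC(=O)OCC
Why: Claisen condensation of the ketone enolate with diethyl carbonate gives β-keto ester 2, whose phenoxide closes the lactone with loss of ethanol (the standard 4-hydroxycoumarin synthesis), so the pyranone ring forms with the methyl group fixed at C5; no stereocentre.

**Step 2**
Reactants: 4 glycolaldehyde dimer (1,4-dioxane-2,5-diol); 5 2-(triphenylphosphoranylidene)propanal
Product: 7 (2E)-4-hydroxy-2-methylbut-2-enal, via glycolaldehyde 6 (not isolated)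
Conditions: 4 (0.55 equiv of dimer), 5 (1.0 equiv), THF, reflux
Reagents that add atoms: none
Why: Wittig olefination of monomeric glycolaldehyde (released from the dimer on heating) with a stabilised α-methyl formyl ylide gives the trisubstituted enal with high E selectivity, which fixes the 2E geometry of the side chain.

**Step 3**
Reactants: 3 4-hydroxy-5-methyl-2H-chromen-2-one; 7 (2E)-4-hydroxy-2-methylbut-2-enal
Product: 8 (2E)-2-methyl-4-[(5-methyl-2-oxo-2H-chromen-4-yl)oxy]but-2-enal
Conditions: PPh3, DIAD, THF, 0 °C to rt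
Reagents that add atoms: none
Why: Mitsunobu reaction in which the acidic 4-OH of 3 (pKa about 4) is alkylated on oxygen by the phosphonium-activated primary allylic alcohol of 7 under neutral conditions that leave the enal and the alkene geometry untouched (minor 2-alkoxychromone or C3-alkyl isomers are removed by chromatography).

**Step 4**
Reactants: 8 (2E)-2-methyl-4-[(5-methyl-2-oxo-2H-chromen-4-yl)oxy]but-2-enal; 9 ˡIpc2B(allyl), the B-allylbis(isopinocampheyl)borane built from (−)-α-pinene
Product: 11 4-{[(2E,4R)-4-hydroxy-3-methylhepta-2,6-dien-1-yl]oxy}-5-methyl-2H-chromen-2-one, via borinate ester 10 (not isolated)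
Conditions: 9 (1.3 equiv, salt-free), Et2O/THF, −78 °C; then NaBO3·4H2O, THF/H2O, 0 °C to rt
Reagents that add atoms: none
Why: Brown asymmetric allylboration, a carbonyl allylation through a chair-like six-membered transition state in which the (−)-α-pinene-derived Ipc groups deliver allyl to the Re face of the aldehyde, forms the C4–C5 bond and sets C4 as R (typically ≥90% ee for α-methyl enals, to be confirmed by Mosher ester analysis), the lactone being inert to the allylborane at −78 °C and to the mild perborate work-up.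

**Step 5**
Reactants: 11 4-{[(2E,4R)-4-hydroxy-3-methylhepta-2,6-dien-1-yl]oxy}-5-methyl-2H-chromen-2-one
Product: 12 4-{[(2E,4R)-4-hydroxy-3,7-dimethylocta-2,6-dien-1-yl]oxy}-5-methyl-2H-chromen-2-one
Conditions: Grubbs II (5 mol%), 2-methyl-2-butene (large excess), CH2Cl2, 40 °C; Ru scavenging, chromatography
Reagents that add atoms: 2-methyl-2-butene, CC=C(C)C
Why: Olefin cross-metathesis in which the terminal alkene exchanges its CH2 terminus for the isopropylidene group of 2-methyl-2-butene with loss of propene, while the deactivated trisubstituted 2,3-alkene, the coumarin and the C4 stereocentre are not touched.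

**Step 6**
Reactants: 12 4-{[(2E,4R)-4-hydroxy-3,7-dimethylocta-2,6-dien-1-yl]oxy}-5-methyl-2H-chromen-2-one
Product: 13 4-{[(2E,4R,5E)-7-hydroperoxy-4-hydroxy-3,7-dimethylocta-2,5-dien-1-yl]oxy}-5-methyl-2H-chromen-2-one
Conditions: O2, tetraphenylporphyrin (cat.), CH2Cl2 (trace pyridine), visible light (λ > 420 nm), −20 to 0 °C; cold chromatography
Reagents that add atoms: dioxygen (as singlet oxygen), O=O
Why: Schenck ene reaction in which singlet oxygen attacks the electron-rich trialkyl 6,7-alkene in preference to the oxygen-deactivated 2,3-alkene and the coumarin, and abstraction of a C5 hydrogen puts OOH on tertiary C7 and moves the double bond to C5=C6 with E geometry without touching C4 (the 6-hydroperoxy-7-ene regioisomer from CH3 abstraction is removed by chromatography).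

**Compound list**
1 | 2'-hydroxy-6'-methylacetophenone | CC(=O)c1c(C)cccc1O | starting material
2 | ethyl 3-(2-hydroxy-6-methylphenyl)-3-oxopropanoate (β-keto ester, sodium salt in the flask) | CCOC(=O)CC(=O)c1c(C)cccc1O | intermediate
3 | 4-hydroxy-5-methyl-2H-chromen-2-one | Cc1cccc2oc(=O)cc(O)c12 | intermediate
4 | glycolaldehyde dimer (1,4-dioxane-2,5-diol) | OC1COC(O)CO1 | starting material
5 | 2-(triphenylphosphoranylidene)propanal | CC(C=O)=P(c1ccccc1)(c1ccccc1)c1ccccc1 | starting material
6 | glycolaldehyde (2-hydroxyacetaldehyde) | OCC=O | intermediate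
7 | (2E)-4-hydroxy-2-methylbut-2-enal | O=C/C(C)=C/CO | intermediate
8 | (2E)-2-methyl-4-[(5-methyl-2-oxo-2H-chromen-4-yl)oxy]but-2-enal | O=C/C(C)=C/COc1cc(=O)oc2cccc(C)c12 | intermediate
9 | ˡIpc2B(allyl), B-allylbis(isopinocampheyl)borane from (−)-α-pinene (its Ipc groups give (1S,2S,3S,5R)-isopinocampheol on oxidation) | C=CCB([C@H]1C[C@H]2C[C@@H]([C@@H]1C)C2(C)C)[C@H]1C[C@H]2C[C@@H]([C@@H]1C)C2(C)C | starting material
10 | (2E,4R)-3-methyl-1-[(5-methyl-2-oxo-2H-chromen-4-yl)oxy]hepta-2,6-dien-4-yl bis(isopinocampheyl)borinate | C/C(=C\COc1cc(=O)oc2cccc(C)c12)[C@H](OB([C@H]1C[C@H]2C[C@@H]([C@@H]1C)C2(C)C)[C@H]1C[C@H]2C[C@@H]([C@@H]1C)C2(C)C)CC=C | intermediate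
11 | 4-{[(2E,4R)-4-hydroxy-3-methylhepta-2,6-dien-1-yl]oxy}-5-methyl-2H-chromen-2-one | C/C(=C\COc1cc(=O)oc2cccc(C)c12)[C@H](O)CC=C | intermediate
12 | 4-{[(2E,4R)-4-hydroxy-3,7-dimethylocta-2,6-dien-1-yl]oxy}-5-methyl-2H-chromen-2-one | C/C(=C\COc1cc(=O)oc2cccc(C)c12)[C@H](O)CC=C(C)C | intermediate
13 | 4-{[(2E,4R,5E)-7-hydroperoxy-4-hydroxy-3,7-dimethylocta-2,5-dien-1-yl]oxy}-5-methyl-2H-chromen-2-one | C/C(=C\COc1cc(=O)oc2cccc(C)c12)[C@H](O)/C=C/C(C)(C)OO | target

**Totals**
Total steps: 6. Longest linear sequence: 5 steps (1 to 3 to 8 to 11 to 12 to 13; the branch from 4 and 5 through 7 is equally long).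

**Steps most likely to fail**

Step 6 (ene regioselectivity). Roughly half of the material is expected to go to the secondary 6-hydroperoxide, and the product is a sensitive hydroperoxide. The fallback sets out from 12 and comes back at 13, and places the peroxide by Markovnikov bromo-hydroperoxidation and elimination instead of an ene reaction. Compound 12 is silylated (TESCl, imidazole, DMF) to the triethylsilyl ether F1. 1,3-Dibromo-5,5-dimethylhydantoin with anhydrous ethereal H2O2 at −40 °C adds Br+ to the electron-rich 6,7-alkene, and H2O2 opens the bromonium ion at the tertiary carbon to give the 6-bromo-7-hydroperoxide F2. 2-Methoxypropene with PPTS caps the OOH as the 2-methoxyprop-2-yl peroxyketal F3, which blocks dioxetane formation. DBU in toluene at 60 °C removes HBr, which can only go towards C5 because C7 has no hydrogen, giving the (5E)-allylic peroxyketal F4. AcOH/THF/H2O at rt cleaves the peroxyketal and the TES ether together and delivers 13.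

Step 3 (O- versus C3- or 2-O-alkylation of the ambident, peri-hindered 4-hydroxycoumarin, and the fragility of enal 7). The fallback sets out from 3 and comes back at 8, and reverses the polarity so that only the ether oxygen can attach. POCl3 with BnEt3NCl (MeCN, reflux) turns 3 into 4-chloro-5-methylcoumarin F5. Sodium prenoxide (3-methylbut-2-en-1-ol, NaH, THF, 0 °C) replaces chloride by addition–elimination at C4 to give the prenyl ether F6. SeO2 (cat.) with t-BuOOH (CH2Cl2, rt) oxidises the (E)-methyl group to a mixture of the (E)-allylic alcohol F7 and 8, and MnO2 converts F7 into 8.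

Step 4 (ee, and survival of the lactone/enol ether through allylboration and oxidative work-up). The fallback sets out from 7 and comes back at 11, and carries out the allylation before the coumarin is attached. Compound 7 is silylated (TBSCl, imidazole, CH2Cl2) to the TBS ether F8. Reagent 9 (Et2O, −78 °C) gives the borinate F9, and standard NaOH/H2O2 work-up gives the (4R)-alcohol F10. TBAF gives the diol F11. A Mitsunobu reaction of F11 with 3 (PPh3, DIAD, THF, 0 °C) etherifies the unhindered primary allylic OH and gives 11.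

**Further compounds**
F1 | step 6 | 5-methyl-4-{[(2E,4R)-3,7-dimethyl-4-(triethylsilyloxy)octa-2,6-dien-1-yl]oxy}-2H-chromen-2-one | C/C(=C\COc1cc(=O)oc2cccc(C)c12)[C@H](O[Si](CC)(CC)CC)CC=C(C)C
F2 | step 6 | 4-{[(2E,4R)-6-bromo-7-hydroperoxy-3,7-dimethyl-4-(triethylsilyloxy)oct-2-en-1-yl]oxy}-5-methyl-2H-chromen-2-one (C6 epimers) | C/C(=C\COc1cc(=O)oc2cccc(C)c12)[C@H](O[Si](CC)(CC)CC)CC(Br)C(C)(C)OO
F3 | step 6 | 4-{[(2E,4R)-6-bromo-7-[(2-methoxypropan-2-yl)peroxy]-3,7-dimethyl-4-(triethylsilyloxy)oct-2-en-1-yl]oxy}-5-methyl-2H-chromen-2-one | C/C(=C\COc1cc(=O)oc2cccc(C)c12)[C@H](O[Si](CC)(CC)CC)CC(Br)C(C)(C)OOC(C)(C)OC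
F4 | step 6 | 4-{[(2E,4R,5E)-7-[(2-methoxypropan-2-yl)peroxy]-3,7-dimethyl-4-(triethylsilyloxy)octa-2,5-dien-1-yl]oxy}-5-methyl-2H-chromen-2-one | C/C(=C\COc1cc(=O)oc2cccc(C)c12)[C@H](O[Si](CC)(CC)CC)/C=C/C(C)(C)OOC(C)(C)OC
F5 | step 3 | 4-chloro-5-methyl-2H-chromen-2-one | Cc1cccc2oc(=O)cc(Cl)c12
F6 | step 3 | 5-methyl-4-[(3-methylbut-2-en-1-yl)oxy]-2H-chromen-2-one | CC(C)=CCOc1cc(=O)oc2cccc(C)c12
F7 | step 3 | 4-{[(2E)-4-hydroxy-3-methylbut-2-en-1-yl]oxy}-5-methyl-2H-chromen-2-one | C/C(CO)=C\COc1cc(=O)oc2cccc(C)c12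
F8 | step 4 | (2E)-4-[(tert-butyldimethylsilyl)oxy]-2-methylbut-2-enal | O=C/C(C)=C/CO[Si](C)(C)C(C)(C)C
F9 | step 4 | (2E,4R)-1-[(tert-butyldimethylsilyl)oxy]-3-methylhepta-2,6-dien-4-yl bis(isopinocampheyl)borinate | C/C(=C\CO[Si](C)(C)C(C)(C)C)[C@H](OB([C@H]1C[C@H]2C[C@@H]([C@@H]1C)C2(C)C)[C@H]1C[C@H]2C[C@@H]([C@@H]1C)C2(C)C)CC=C
F10 | step 4 | (2E,4R)-1-[(tert-butyldimethylsilyl)oxy]-3-methylhepta-2,6-dien-4-ol | C/C(=C\CO[Si](C)(C)C(C)(C)C)[C@H](O)CC=C
F11 | step 4 | (2E,4R)-3-methylhepta-2,6-diene-1,4-diol | C/C(=C\CO)[C@H](O)CC=C
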